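All runs stem from a simulated flask on assumed constants; noise was put on by code.

- In a closed flask with this overall equation, one Rgt leaves for each Prd that appears, bound forms aside. A flask that stalls with both partners present has therefore lost its rate, and the useful question is how much Prd the rate can still buy.

| flask | Sub | Rgt | Cat | time |
|---|---|---|---|---|
| Sunday's | 0.800 M | 0.880 M | 0.0800 M |  |
| Wednesday's | 0.400 M | 0.480 M | 0.0800 M |  |
| Monday's | 0.800 M | 1.80 M | 0.0800 M |  |
| Saturday's | 1.20 M | 0.880 M | 0.0800 M |  |
| Thursday's | 0.800 M | 0.880 M | 0.0800 M | 160 min |

| run | time / min | [Prd] / M |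
|---|---|---|
| Sunday's run | 1.6 | 0.074 |
| Sunday's run | 2.8 | 0.110 |
| Sunday's run | 4.8 | 0.201 |
| Sunday's run | 8.2 | 0.309 |
| Sunday's run | 14 | 0.420 |
| Sunday's run | 24 | 0.536 |
| Sunday's run | 41 | 0.581 |
| Wednesday's run | 1.6 | 0.046 |
| Wednesday's run | 2.8 | 0.076 |
| Wednesday's run | 4.8 | 0.129 |
| Wednesday's run | 8.2 | 0.170 |
| Wednesday's run | 14 | 0.246 |
| Wednesday's run | 24 | 0.288 |
| Wednesday's run | 41 | 0.299 |
| Monday's run | 1.6 | 0.107 |
| Monday's run | 2.8 | 0.196 |
| Monday's run | 4.8 | 0.315 |
| Monday's run | 8.2 | 0.493 |
| Monday's run | 14 | 0.639 |
| Monday's run | 24 | 0.736 |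
| Monday's run | 41 | 0.800 |
| Saturday's run | 1.6 | 0.072 |
| Saturday's run | 2.8 | 0.128 |
| Saturday's run | 4.8 | 0.181 |
| Saturday's run | 8.2 | 0.297 |
| Saturday's run | 14 | 0.412 |
| Saturday's run | 24 | 0.528 |
| Saturday's run | 41 | 0.584 |

(standard deviation of a reading: 0.008 M)

- Overall: Sub + Rgt -> Prd, with Cat as catalyst.
- Constant volume, constant temperature.
- Readings of a species count what is bound in complexes too.
- "The second partner" is Rgt.
- An order is taken over about fifteen percent of the charge, up and down.

* order of the initial rate in [Rgt], near the charge of the Sunday's run, the rate being that where two percent of its Sub are Prd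
* order of the initial rate in [Sub], near the charge of the Sunday's run, the rate being that where two percent of its Sub are Prd (one fixed amount of Prd, the same in the runs compared)
* the Wednesday's run starts with 0.400 M less of Sub and of Rgt than the Sunday's run, and with no Prd. Compared where both hold the same amount of Sub, once fifteen percent of what the Wednesday's run was charged with has turned into Prd, is the Wednesday's run faster, slower or alike (within a tenth)?
* Prd in the Thursday's run at 160 min, as a share of the Sub charged

- Sunday's flask averages 0.0419 M min⁻¹ over its first 4.8 min, but only 0.002647 M min⁻¹ over its last interval, a reading that carries the scatter. The rate has fallen by a factor of 15.8.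
- With 1.20 M of Sub, Saturday's flask holds 0.297 M at 8.2 min, against 0.309 M in Sunday's flask with 0.800 M, so this reckoning puts the early order in Sub near zero and, as an assumption, takes the factor from Sub as near one.
- Monday's early rate against Sunday's gives an order in Rgt of 0.628 over that wide span of Rgt. With this order, this reckoning puts the slowing from the Rgt used between Sunday's two stretches at a factor of 1.74.
- The remaining factor, 9.07, is larger than the Rgt factor, and this reckoning assigns it to working Cat leaving service. At the asked point, Wednesday's and Sunday's flasks hold the same Sub and the same Rgt, though not the same Prd. Over the readings around that point, Wednesday's younger flask makes 0.0250 M min⁻¹, faster than Sunday's older flask at 0.0116 M min⁻¹, a ratio of 2.16 read from scattered readings.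
- Dividing the rate lost by the Prd made removes time. In Sunday's flask, that ratio of rate lost to Prd made is 0.0857 min⁻¹, so its late rate still buys a little more Prd. Carrying this straight line on, this reckoning puts the end at 0.589 M, which is 73.7% of the Sub in Thursday's flask, charged like Sunday's.
- Suppose Cat is lost from the form that meets Rgt. Then the rate of Prd divided by the rate of Cat loss, the partition ratio, is a constant times Rgt and holds no time. Summed over the loss of the Cat charge, this makes that constant times the Cat charge equal to the survival exponent, the natural logarithm of Rgt charged over Rgt left at the end, which Sunday's flask puts at 1.11.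
- The forecast gives 0.7 and 0.05 for the orders in Rgt and Sub, faster for Wednesday's flask and 75% for Thursday's, reading the stall as “time-dependent catalyst death, not product inhibition”; its Rgt order and its Thursday share stand above the 0.628 and 73.7% reckoned here.
- The flask gives orders of 0.59 in Rgt and −0.0098 in Sub near Sunday's charge. Wednesday's flask is faster, by a ratio of 2.5, and Thursday's flask reaches 74.7%.

    Cat + Sub → Cat.Sub (3.210 M⁻¹ min⁻¹)
    Cat.Sub + Rgt → G (4.302 M⁻¹ min⁻¹)
    G → Prd + Cat (12.72 min⁻¹)
    Cat.Sub + Sub ⇌ Cat.Sub2, settled at all times (3.220 M⁻¹)
    Cat.Sub → X + Sub (0.3030 min⁻¹)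

- Cat.Sub feeds both G and X, so it cancels from the ratio, leaving a partition ratio of 14.2 M⁻¹ times Rgt. Over the Cat charge, the exponent is 1.14, against 1.11 from Sunday's readings and 1.14 from Thursday's result. Thursday's flask without the passing of Cat.Sub into X + Sub reaches 100% instead of 74.7%. In Monday's flask, the exponent 1.11 allows 1.21 M of Prd, more than its 0.800 M of Sub, and its last reading stands at 0.800 M.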